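**Plan**

- Retrosynthesis: the C3–aroyl bond is cut first (acylation of a C3 vinyllithium). C3 and C4 are then taken out of ring B (cut C2–C3 and C4–C5, join C2–C5), which leaves a bicyclo[3.1.1]heptane-6,7-dione. Its four-membered ring is cut into two dialkylketenes (one C–C(=O) bond at C1, one at C5), i.e. an acyclic 2,6-digeranylpimelic acid, which is cut at both C–geranyl bonds, at C5–C6 (Wittig) and at C7–prenyl.
- Enabling feature: ring B (C1–C2–C3–C4–C5–C9) is a cyclohexane-1,3,5-trione whose carbons C1 and C5 are quaternary and flank the C9 carbonyl. The four atoms C1–C2–C5–C9 are therefore the 1,3-cyclobutanedione dimer of two ketenes, and only the C3–C4 unit is missing.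
- Forward: chain assembly (steps 1–8); ring A and the four-membered ring together by intramolecular ketene dimerization (step 9); two-carbon ring expansion to ring B with ethoxyacetylide (step 10); C3 aroylation and deprotection (steps 13, 14).
- Stereochemistry: C7 by Evans alkylation with (S)-4-benzyl-2-oxazolidinone; C1 and C5 arise in step 10 under control of C7; the E-alkenes come from geranyl bromide.

Key step: step 10

Remark: the locants of the target are used for all intermediates. C1 is the bridgehead next to CMe2 (C8), C5 the other bridgehead, C9 the bridging carbonyl; ring A = C1–C8–C7–C6–C5–C9, ring B = C1–C2–C3–C4–C5–C9. Geranyl = (2E)-3,7-dimethylocta-2,6-dien-1-yl, prenyl = 3-methylbut-2-en-1-yl. The target is taken as the C4-enol tautomer.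
Remark: 13, 14 and 15 are carried as mixtures of epimers at the two carbons that become ketene carbons in step 9, where both centers are erased.

**Route**

Step 1
Reactants: 1 3,3-dimethylglutaric anhydride; 2 (4S)-4-benzyl-1,3-oxazolidin-2-one
Product: 4 methyl 5-[(4S)-4-benzyl-2-oxo-1,3-oxazolidin-3-yl]-3,3-dimethyl-5-oxopentanoate, via lithium carboxylate 3 (not isolated)
Conditions: 2, n-BuLi, THF, −78 °C; then 1, −78 → 0 °C; then MeI, DMF, rt
Reagents that add atoms: iodomethane, CI
Why: N-acylation of the lithiated oxazolidinone by the symmetrical anhydride, followed by SN2 esterification of the lithium carboxylate, should give the imide ester without any regiochemical issue or new stereocenter.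

Step 2
Reactants: 4 imide ester; 5 prenyl bromide
Product: 6 methyl (4S)-4-[(4S)-4-benzyl-2-oxo-1,3-oxazolidine-3-carbonyl]-3,3,7-trimethyloct-6-enoate
Conditions: NaN(SiMe3)2, THF, −78 °C; then 5, −78 → −30 °C
Reagents that add atoms: none
Why: Evans asymmetric alkylation, in which the chelated Z-sodium enolate of the imide (more acidic than the ester) is alkylated on the face away from the benzyl group, should set the future C7 center.

Step 3
Reactants: 6 prenylated imide
Product: 7 methyl (4S)-4-[(ethylsulfanyl)carbonyl]-3,3,7-trimethyloct-6-enoate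
Conditions: EtSH, n-BuLi, THF, −78 → 0 °C; then aq. NH4Cl
Reagents that add atoms: ethanethiol, CCS
Why: transthioesterification by the small, weakly basic lithium thiolate should cleave the auxiliary at the exocyclic carbonyl without epimerization and leave the methyl ester untouched.

Step 4
Reactants: 7 thioester
Product: 8 methyl (4S)-4-formyl-3,3,7-trimethyloct-6-enoate
Conditions: Et3SiH, Pd/C (10 wt% Pd, catalytic), acetone, rt
Reagents that add atoms: none
Why: Fukuyama reduction of a thioester stops at the aldehyde and should spare the ester and the trisubstituted alkene.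

Step 5
Reactants: 8 aldehyde; 9 methyl (triphenylphosphoranylidene)acetate
Product: 10 dimethyl (2E,4R)-5,5-dimethyl-4-(3-methylbut-2-en-1-yl)hept-2-enedioate
Conditions: toluene, 80 °C
Reagents that add atoms: none
Why: Wittig olefination with the stabilized ylide should give the E-enoate under neutral conditions that do not epimerize the hindered α-center of the aldehyde.

Step 6
Reactants: 10 enoate
Product: 11 dimethyl (4S)-3,3-dimethyl-4-(3-methylbut-2-en-1-yl)heptanedioate
Conditions: Mg, MeOH, 0 °C → rt
Reagents that add atoms: none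
Why: conjugate reduction by electron transfer from Mg in MeOH should saturate only the electron-poor enoate double bond and leave the prenyl alkene and the C7 center untouched.

Step 7
Reactants: 11 diester; 12 geranyl bromide (first equivalent)
Product: 13 dimethyl (4R)-2,6-digeranyl-3,3-dimethyl-4-prenylheptanedioate (mixture of epimers at C2 and C6 of the chain)
Conditions: 11 added to LiN(i-Pr)2 (2.3 equiv), THF, −78 °C; DMPU; then geranyl bromide 12 (2.5 equiv in all, two of them incorporated), −78 → −20 °C
Reagents that add atoms: geranyl bromide (second equivalent), CC(C)=CCC/C(C)=C/CBr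
Why: twofold ester enolate alkylation of the preformed dilithium bis(enolate), in which no neutral ester is left for a Dieckmann condensation, should take up one geranyl bromide at each of the two α-carbons (two equivalents in all), and the two new centers need no control because both become ketene carbons.

Step 8
Reactants: 13 digeranyl diester
Product: 14 (4R)-2,6-digeranyl-3,3-dimethyl-4-prenylheptanedioic acid
Conditions: NaSEt, DMF, 80 °C; then 1 M HCl, 0 °C
Reagents that add atoms: none
Why: SN2 demethylation by thiolate at the O-methyl carbons avoids attack at the hindered acyl carbons and should leave the five alkenes untouched.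

Step 9
Reactants: 14 diacid
Product: 17 (3R)-1,5-digeranyl-2,2-dimethyl-3-prenylbicyclo[3.1.1]heptane-6,7-dione, via bis(acid chloride) 15 (not isolated), via bis(ketene) 16 (not isolated)
Conditions: Me2C=C(Cl)NMe2, CH2Cl2, 0 °C → rt; concentrate; then slow addition to Et3N, toluene, 100 °C (0.005 M)
Reagents that add atoms: none
Why: Proposed new method: neutral chloroenamine-mediated formation of the bis(acid chloride) and twofold dehydrochlorination should give the tethered bis(dialkylketene) 16, whose ketene units, held three atoms apart by C6–C7–C8, combine head to tail in an intramolecular [2+2] cyclodimerization (each ketene carbon C1 or C5 bonding to the carbonyl carbon of the other ketene) to the 1,3-cyclobutanedione that closes ring A and the four-membered ring at once, the closest known reactions being the thermal dimerization of dimethylketene to 2,2,4,4-tetramethylcyclobutane-1,3-dione and the high-dilution cyclization of bifunctional ketenes, while the two epimeric centers of 14 vanish in the ketenes so that C7 remains the only stereocenter.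

Step 10
Reactants: 17 bicyclic dione; 18 ethoxyacetylene
Product: 21 (1R,5S,7R)-4-ethoxy-1,5-digeranyl-8,8-dimethyl-7-prenylbicyclo[3.3.1]non-3-ene-2,9-dione, via lithium alkoxide 19 (not isolated), via ynone enolate 20 (not isolated)
Conditions: 18, n-BuLi, THF, −78 °C; then 17 (18 in 1.05 equiv), −78 → 0 °C; then t-BuOH, 0 °C → rt; aq. NH4Cl
Reagents that add atoms: none
Why: Proposed new method: lithium ethoxyacetylide adds to one carbonyl bridge of the strained, non-enolizable 1,3-dione, the β-keto alkoxide 19 opens by retro-Claisen cleavage of the C2–C5 bond to the ketone enolate 20 that carries a 3-ethoxyprop-2-ynoyl group on C1, and the enolate carbon C5 then adds to the ethoxy-bearing alkyne carbon while t-BuOH protonates C3, so that the alkyne is inserted into the C2–C5 bond and the four-membered ring C1–C2–C5–C9 becomes the six-membered ring B. The closest known reaction types are the ring opening of 2,2,4,4-tetraalkylcyclobutane-1,3-diones by nucleophiles, the two-carbon ring expansion of cyclic β-dicarbonyl compounds by insertion of alkynes or arynes into the C–C(=O) bond, and the conjugate addition of enolates to ynones. Ring B closes in a 6-endo-dig mode, and the cis 1,3-diaxial attachment of C2 and C4 to ring A is enforced because the ynone is tethered to C1. C1 and C5 are not stereogenic in 17 and become stereocenters by the choice of carbonyl bridge: attack from the open sector between the two carbonyl bridges turns the alkoxide oxygen toward the three-carbon bridge, which should be tolerated only at the carbonyl on the side of H-7, so that the prenyl group at C7 ends up exo (equatorial on ring A) as in the target. The step needs carbon and not oxygen attack of the enolate on the ynone, which the lithium counter-ion and the soft acceptor should secure, and a single addition of the acetylide, which the stoichiometry at −78 °C and the enolate form of the remaining ketone should secure. Cleavage of the C1–C2 bond in place of C2–C5 would only give the regioisomeric enol ether, which leads to the same trione.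

Step 11
Reactants: 22 3,4-dihydroxybenzoic acid
Product: 23 tert-butyldimethylsilyl 3,4-bis[(tert-butyldimethylsilyl)oxy]benzoate
Conditions: TBSCl (3.5 equiv), imidazole, DMF, rt
Reagents that add atoms: tert-butyldimethylsilyl chloride, CC(C)(C)[Si](C)(C)Cl
Why: exhaustive silylation of both phenols and the acid should give a compound in which only the silyl ester reacts in the next step.

Step 12
Reactants: 23 tris(silyl) compound
Product: 24 3,4-bis[(tert-butyldimethylsilyl)oxy]benzoyl chloride
Conditions: (COCl)2, DMF (catalytic), CH2Cl2, 0 °C → rt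
Reagents that add atoms: oxalyl chloride, ClC(=O)C(=O)Cl
Why: the chloroiminium (Vilsmeier-type) reagent converts a silyl ester directly into the acid chloride with loss of the silyl chloride, so the aryl silyl ethers should survive.

Step 13
Reactants: 21 vinylogous ester; 24 aroyl chloride
Product: 25 (1S,5S,7R)-3-{3,4-bis[(tert-butyldimethylsilyl)oxy]benzoyl}-4-ethoxy-1,5-digeranyl-8,8-dimethyl-7-prenylbicyclo[3.3.1]non-3-ene-2,9-dione
Conditions: 2,2,6,6-tetramethylpiperidine, n-BuLi, THF, 0 °C; 21, −78 °C; then 24, −78 → −40 °C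
Reagents that add atoms: none
Why: C3–H is the only acidic position left (both bridgeheads are quaternary), so vinylic lithiation of the vinylogous ester by the hindered lithium amide and acylation of the vinyllithium by the acid chloride should install the aroyl group without touching a stereocenter.

Step 14
Reactants: 25 protected triketone
Product: 26 (1S,5S,7R)-3-(3,4-dihydroxybenzoyl)-4-hydroxy-1,5-digeranyl-8,8-dimethyl-7-prenylbicyclo[3.3.1]non-3-ene-2,9-dione (CNP0178719.1)
Conditions: LiOH·H2O, dioxane/H2O, 90 °C, argon; then 1 M HCl, 0 °C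
Reagents that add atoms: water (as hydroxide), O
Why: hydroxide should cleave the two aryl silyl ethers and replace the ethoxy group of the doubly activated vinylogous ester by addition–elimination at C4, which releases the enolized β-triketone as its anion (acidified at the end) without affecting C1, C5 or C7.

**Compound list**

1 | 3,3-dimethylglutaric anhydride | O=C1CC(C)(C)CC(=O)O1 | starting material
2 | (4S)-4-benzyl-1,3-oxazolidin-2-one | O=C1N[C@@H](Cc2ccccc2)CO1 | starting material
3 | lithium 5-[(4S)-4-benzyl-2-oxo-1,3-oxazolidin-3-yl]-3,3-dimethyl-5-oxopentanoate | [Li+].[O-]C(=O)CC(C)(C)CC(=O)N1C(=O)OC[C@@H]1Cc1ccccc1 | intermediate (not isolated)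
4 | methyl 5-[(4S)-4-benzyl-2-oxo-1,3-oxazolidin-3-yl]-3,3-dimethyl-5-oxopentanoate | COC(=O)CC(C)(C)CC(=O)N1C(=O)OC[C@@H]1Cc1ccccc1 | intermediate
5 | prenyl bromide (1-bromo-3-methylbut-2-ene) | CC(C)=CCBr | starting material
6 | methyl (4S)-4-[(4S)-4-benzyl-2-oxo-1,3-oxazolidine-3-carbonyl]-3,3,7-trimethyloct-6-enoate | COC(=O)CC(C)(C)[C@H](CC=C(C)C)C(=O)N1C(=O)OC[C@@H]1Cc1ccccc1 | intermediate
7 | methyl (4S)-4-[(ethylsulfanyl)carbonyl]-3,3,7-trimethyloct-6-enoate | COC(=O)CC(C)(C)[C@H](CC=C(C)C)C(=O)SCC | intermediate
8 | methyl (4S)-4-formyl-3,3,7-trimethyloct-6-enoate | COC(=O)CC(C)(C)[C@H](CC=C(C)C)C=O | intermediate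
9 | methyl (triphenylphosphoranylidene)acetate | COC(=O)C=P(c1ccccc1)(c1ccccc1)c1ccccc1 | starting material
10 | dimethyl (2E,4R)-5,5-dimethyl-4-(3-methylbut-2-en-1-yl)hept-2-enedioate | COC(=O)/C=C/[C@@H](CC=C(C)C)C(C)(C)CC(=O)OC | intermediate
11 | dimethyl (4S)-3,3-dimethyl-4-(3-methylbut-2-en-1-yl)heptanedioate | COC(=O)CC[C@@H](CC=C(C)C)C(C)(C)CC(=O)OC | intermediate
12 | geranyl bromide ((2E)-1-bromo-3,7-dimethylocta-2,6-diene) | CC(C)=CCC/C(C)=C/CBr | starting material
13 | dimethyl (4R)-2,6-digeranyl-3,3-dimethyl-4-prenylheptanedioate, epimers at C2 and C6 | COC(=O)C(C/C=C(\C)CCC=C(C)C)C[C@@H](CC=C(C)C)C(C)(C)C(C/C=C(\C)CCC=C(C)C)C(=O)OC | intermediate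
14 | (4R)-2,6-digeranyl-3,3-dimethyl-4-prenylheptanedioic acid, epimers at C2 and C6 | OC(=O)C(C/C=C(\C)CCC=C(C)C)C[C@@H](CC=C(C)C)C(C)(C)C(C/C=C(\C)CCC=C(C)C)C(=O)O | intermediate
15 | (4R)-2,6-digeranyl-3,3-dimethyl-4-prenylheptanedioyl dichloride | ClC(=O)C(C/C=C(\C)CCC=C(C)C)C[C@@H](CC=C(C)C)C(C)(C)C(C/C=C(\C)CCC=C(C)C)C(Cl)=O | intermediate (not isolated)
16 | (4R)-2,6-digeranyl-3,3-dimethyl-4-prenylhepta-1,6-diene-1,7-dione (bis-ketene) | O=C=C(C/C=C(\C)CCC=C(C)C)C[C@@H](CC=C(C)C)C(C)(C)C(C/C=C(\C)CCC=C(C)C)=C=O | intermediate (not isolated)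
17 | (3R)-1,5-digeranyl-2,2-dimethyl-3-prenylbicyclo[3.1.1]heptane-6,7-dione | O=C1C2(C/C=C(\C)CCC=C(C)C)C[C@@H](CC=C(C)C)C(C)(C)C1(C/C=C(\C)CCC=C(C)C)C2=O | intermediate
18 | ethoxyacetylene (ethoxyethyne) | C#COCC | starting material
19 | lithium alkoxide from addition of the acetylide to the carbonyl bridge of 17 on the side of H-7, alkynyl group in the sector between the two carbonyl bridges | [Li+].CC(C)=CCC/C(C)=C/C[C@]12C[C@@H](CC=C(C)C)C(C)(C)[C@](C/C=C(\C)CCC=C(C)C)([C@@]1([O-])C#COCC)C2=O | intermediate (not isolated)
20 | lithium enolate (C5=C9–OLi) of 2,6-digeranyl-2-(3-ethoxyprop-2-ynoyl)-3,3-dimethyl-4-prenylcyclohexanone, C1 and C7 as in 21 | [Li+].CC(C)=CCC/C(C)=C/CC1=C([O-])[C@@](C/C=C(\C)CCC=C(C)C)(C(=O)C#COCC)C(C)(C)[C@H](CC=C(C)C)C1 | intermediate (not isolated)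
21 | (1R,5S,7R)-4-ethoxy-1,5-digeranyl-8,8-dimethyl-7-prenylbicyclo[3.3.1]non-3-ene-2,9-dione | CC(C)=CCC/C(C)=C/C[C@]12C[C@@H](CC=C(C)C)C(C)(C)[C@](C/C=C(\C)CCC=C(C)C)(C(=O)C=C1OCC)C2=O | intermediate
22 | 3,4-dihydroxybenzoic acid | O=C(O)c1ccc(O)c(O)c1 | starting material
23 | tert-butyldimethylsilyl 3,4-bis[(tert-butyldimethylsilyl)oxy]benzoate | CC(C)(C)[Si](C)(C)OC(=O)c1ccc(O[Si](C)(C)C(C)(C)C)c(O[Si](C)(C)C(C)(C)C)c1 | intermediate
24 | 3,4-bis[(tert-butyldimethylsilyl)oxy]benzoyl chloride | O=C(Cl)c1ccc(O[Si](C)(C)C(C)(C)C)c(O[Si](C)(C)C(C)(C)C)c1 | intermediate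
25 | (1S,5S,7R)-3-{3,4-bis[(tert-butyldimethylsilyl)oxy]benzoyl}-4-ethoxy-1,5-digeranyl-8,8-dimethyl-7-prenylbicyclo[3.3.1]non-3-ene-2,9-dione | CC(C)=CCC/C(C)=C/C[C@]12C[C@@H](CC=C(C)C)C(C)(C)[C@](C/C=C(\C)CCC=C(C)C)(C(=O)C(C(=O)c3ccc(O[Si](C)(C)C(C)(C)C)c(O[Si](C)(C)C(C)(C)C)c3)=C1OCC)C2=O | intermediate
26 | (1S,5S,7R)-3-(3,4-dihydroxybenzoyl)-4-hydroxy-1,5-digeranyl-8,8-dimethyl-7-prenylbicyclo[3.3.1]non-3-ene-2,9-dione | CC(C)=CCC/C(C)=C/C[C@]12C[C@@H](CC=C(C)C)C(C)(C)[C@](C/C=C(\C)CCC=C(C)C)(C(=O)C(C(=O)c3ccc(O)c(O)c3)=C1O)C2=O | target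

**Count and risks**

Total steps: 14 (12 in the main line, 2 for acid chloride 24). Longest linear sequence: 12 steps (steps 1–10, 13, 14).

Steps most likely to fail:

1. Step 10 (Proposed new method). The acetylide adduct may fail to fragment, the ring-opened enolate may close through oxygen to a pyranone, the ynone may take up a second acetylide, or addition may occur at the other carbonyl bridge and give the C7-epimeric series. Fallback with known chemistry, from 17 back to 21: 17 would be opened with LiCH2CO2t-Bu (THF, −78 → 0 °C), a nucleophilic retro-Claisen ring opening of the kind known from the alcoholysis of tetraalkylcyclobutanediones, to the β-keto ester tert-butyl 3-(1,3-digeranyl-6,6-dimethyl-2-oxo-5-prenylcyclohexyl)-3-oxopropanoate F1. Heating F1 in toluene (110 °C) should expel tert-butanol, and the acylketene should acylate the enol carbon C5 as in the second bond formation of an Effenberger cyclization, giving the bicyclic trione (1R,5S,7R)-1,5-digeranyl-4-hydroxy-8,8-dimethyl-7-prenylbicyclo[3.3.1]non-3-ene-2,9-dione F2. O-Ethylation of F2 at the less hindered enol oxygen (triethyloxonium tetrafluoroborate, i-Pr2NEt, CH2Cl2) returns to 21.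

2. Step 9 (Proposed new method). Dehydrochlorination at the neopentyl-type acid chloride may be slow, and the bis-ketene may oligomerize, add to the prenyl alkene in an intramolecular [2+2] cycloaddition, or dimerize to the alkylidene β-lactone in place of the 1,3-dione. Fallback with known chemistry, from 13 back to 21: Dieckmann condensation of 13 (KN(SiMe3)2 in excess, THF) would give the monocyclic β-keto ester methyl 1,3-digeranyl-4,4-dimethyl-2-oxo-5-prenylcyclohexane-1-carboxylate F3. Krapcho dealkoxycarbonylation (LiCl, wet DMSO, 150 °C) gives 2,6-digeranyl-3,3-dimethyl-4-prenylcyclohexan-1-one F4. Silylation (TBSOTf, Et3N) gives the silyl enol ether tert-butyl[(2,6-digeranyl-5,5-dimethyl-4-prenylcyclohex-1-en-1-yl)oxy]dimethylsilane F5. Effenberger cyclization of F5 with malonyl dichloride (then KOH, BnEt3NCl), which in related cases takes place on the face away from the C7 substituent, would give the trione F2 of the preceding fallback, and its O-ethylation returns to 21.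

3. Step 7. Alkylation at the neopentyl-type α-carbon may stay incomplete, and the half-alkylated enolate may then undergo Dieckmann condensation onto the other ester on warming. Fallback, from 11 back to 14: 11 would be saponified (LiOH, THF/H2O) to (4S)-3,3-dimethyl-4-prenylheptanedioic acid F6. Its bis(enediolate) (LiN(i-Pr)2, 4.4 equiv, THF/HMPA), which cannot undergo a Claisen condensation, would be alkylated with two equivalents of 12 in the manner of carboxylic acid dianion alkylations to give 14 directly, so that step 8 is not needed.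

**Further compounds**

F1 | step 10 | tert-butyl 3-(1,3-digeranyl-6,6-dimethyl-2-oxo-5-prenylcyclohexyl)-3-oxopropanoate, quaternary carbon and C7 as in 21 | CC(C)(C)OC(=O)CC(=O)[C@]1(C/C=C(\C)CCC=C(C)C)C(=O)C(C/C=C(\C)CCC=C(C)C)C[C@@H](CC=C(C)C)C1(C)C
F2 | step 10 | (1R,5S,7R)-1,5-digeranyl-4-hydroxy-8,8-dimethyl-7-prenylbicyclo[3.3.1]non-3-ene-2,9-dione | CC(C)=CCC/C(C)=C/C[C@]12C[C@@H](CC=C(C)C)C(C)(C)[C@](C/C=C(\C)CCC=C(C)C)(C(=O)C=C1O)C2=O
F3 | step 9 | methyl 1,3-digeranyl-4,4-dimethyl-2-oxo-5-prenylcyclohexane-1-carboxylate | COC(=O)C1(C/C=C(\C)CCC=C(C)C)C[C@@H](CC=C(C)C)C(C)(C)C(C/C=C(\C)CCC=C(C)C)C1=O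
F4 | step 9 | 2,6-digeranyl-3,3-dimethyl-4-prenylcyclohexan-1-one | O=C1C(C/C=C(\C)CCC=C(C)C)C[C@@H](CC=C(C)C)C(C)(C)C1C/C=C(\C)CCC=C(C)C
F5 | step 9 | tert-butyl[(2,6-digeranyl-5,5-dimethyl-4-prenylcyclohex-1-en-1-yl)oxy]dimethylsilane | CC(C)(C)[Si](C)(C)OC1=C(C/C=C(\C)CCC=C(C)C)C[C@@H](CC=C(C)C)C(C)(C)C1C/C=C(\C)CCC=C(C)C
F6 | step 7 | (4S)-3,3-dimethyl-4-(3-methylbut-2-en-1-yl)heptanedioic acid | OC(=O)CC[C@@H](CC=C(C)C)C(C)(C)CC(=O)O
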